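## Plan

Chamigrene numbering: spiro C6; ring A is C6–C7(=C14H2)–C8–C9–C10(Br)–C11(Me2); ring B is C6–C1–C2(Cl)–C3(Me,Br)–C4–C5.
Cuts: C3–Br and C2–Cl go back through a chlorohydrin and an epoxide to the C2=C3 alkene, and C3–CH3 to the enol triflate of a C3 ketone. Ring B is then opened at C6–C5 (Michael) and C2–C1 (aldol) to a brominated β-cyclocitral and a four-carbon enone, and ring A at C6–C11 to an epoxygeranyl ester.
Forward: ring A closes first (radical epoxy-polyene cyclisation, then bromide for hydroxyl), ring B is annulated onto the cyclocitral dienolate, and the ring-B halogens come last.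
Stereochemistry: C10 comes from a Shi epoxidation (kept in the cyclisation, inverted once by bromide). C6 is set by C10 in the Michael addition. C2 and C3 come from epoxidation anti to C7, diaxial chloride opening, and bromide substitution with retention through a chloronium ion.

Key step: step 6

Remark: the four-carbon enone is used as its α-trimethylsilyl derivative, a methyl vinyl ketone equivalent that tolerates a preformed lithium dienolate and loses silicon in the same flask; it and the L-fructose-derived ketone catalyst are taken as purchasable, and reagents that contribute atoms are numbered as starting materials.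

## Route

Step 1
Reactants: 1 geranyl acetate; 2 potassium peroxymonosulfate (active salt of Oxone)
Product: 3 (S)-6,7-epoxygeranyl acetate
Conditions: L-fructose-derived Shi ketone (cat.), KHSO5 (Oxone), K2CO3, Bu4NHSO4, MeCN/CH2(OMe)2/aq. Na2B4O7 buffer, 0 °C
Reagents that add atoms: potassium peroxymonosulfate, [K+].[O-]S(=O)(=O)OO
Why: Shi epoxidation with the dioxirane formed from the chiral ketone should take the electron-rich 6,7-alkene and spare the 2,3-alkene, which the allylic acetate deactivates, and since the usual D-fructose-derived ketone gives (R)-epoxides from trisubstituted alkenes through its spiro transition state, its enantiomer should set the (S) centre that becomes C10.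

Step 2
Reactants: 3 (S)-6,7-epoxygeranyl acetate
Product: 4 [(1R,3S)-3-hydroxy-2,2-dimethyl-6-methylidenecyclohexyl]methyl acetate
Conditions: Cp2TiCl2 (2.2 equiv), Mn dust, THF, rt (Cp2TiCl, trivalent titanium, formed in the flask); aq. NaH2PO4 work-up
Reagents that add atoms: none
Why: Homolytic opening of the epoxide by Cp2TiCl (Nugent–RajanBabu conditions) gives the tertiary radical at the future C11, which closes ring A by 6-endo-trig attack on the trisubstituted alkene through a chair, a second Cp2TiCl traps the new tertiary radical and β-hydride elimination gives the exocyclic alkene, the carbinol centre keeping its (S) configuration because its C–O bond is never broken and the chair placing the acetoxymethyl group cis to the hydroxyl.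

Step 3
Reactants: 4 [(1R,3S)-3-hydroxy-2,2-dimethyl-6-methylidenecyclohexyl]methyl acetate; 5 tetrabromomethane
Product: 6 [(1R,3R)-3-bromo-2,2-dimethyl-6-methylidenecyclohexyl]methyl acetate
Conditions: CBr4, P(n-Oct)3, toluene, 70 °C
Reagents that add atoms: tetrabromomethane, BrC(Br)(Br)Br
Why: Appel reaction in which bromide displaces the alkoxyphosphonium ion by SN2 with inversion to the (R)-bromide, the flexible monocyclic ring being able to present the leaving group axially, the arrangement from which neopentylic secondary alcohols flanked by a gem-dimethyl group are known to undergo this displacement.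

Step 4
Reactants: 6 [(1R,3R)-3-bromo-2,2-dimethyl-6-methylidenecyclohexyl]methyl acetate
Product: 7 [(1R,3R)-3-bromo-2,2-dimethyl-6-methylidenecyclohexyl]methanol
Conditions: K2CO3 (cat.), MeOH, 0 °C
Reagents that add atoms: none
Why: Carbonate-catalysed transesterification removes the primary acetate as methyl acetate under conditions too mild to touch the hindered secondary bromide, and no stereocentre is affected.

Step 5
Reactants: 7 [(1R,3R)-3-bromo-2,2-dimethyl-6-methylidenecyclohexyl]methanol
Product: 9 (5R)-5-bromo-2,6,6-trimethylcyclohex-1-ene-1-carbaldehyde, via bromo-γ-cyclocitral 8 (not isolated)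
Conditions: Dess–Martin periodinane, CH2Cl2, 0 °C → rt; then DBU (excess), rt
Reagents that add atoms: none
Why: Dess–Martin oxidation gives the β,γ-unsaturated aldehyde 8, whose doubly activated α-hydrogen is removed by DBU so that reprotonation at the methylidene carbon moves the alkene into conjugation under thermodynamic control, which erases the aldehyde-bearing stereocentre and leaves the bromide centre untouched.

Step 6
Reactants: 9 (5R)-5-bromo-2,6,6-trimethylcyclohex-1-ene-1-carbaldehyde; 10 3-(trimethylsilyl)but-3-en-2-one
Product: 15 (6S,10R)-10-bromochamigra-1,7(14)-dien-3-one, via lithium dienolate 11 (not isolated), via silyl keto aldehyde 12 (not isolated), via keto aldehyde 13 (not isolated), via aldol 14 (not isolated)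
Conditions: LiN(i-Pr)2, THF, −78 °C; 10, −78 → −30 °C; then NaOMe (cat.), MeOH, −30 °C → rt
Reagents that add atoms: 3-(trimethylsilyl)but-3-en-2-one, CC(=O)C(=C)[Si](C)(C)C
Why: LiN(i-Pr)2 bound to the carbonyl oxygen of the s-cis enal removes a proton from the C14 methyl, which lies cis to the formyl group, and not from C8, so that the exocyclic dienolate 11 forms; as a lithium dienolate it attacks the silyl enone through its α-carbon C6 (Michael addition, C6–C5), which creates the quaternary centre, leaves C7=C14 exocyclic and ends in a silyl-stabilised enolate that does not go on to polymerise. Methoxide then removes silicon from 12, and the methyl ketone enolate of 13 adds to the non-enolisable aldehyde (C2–C1), closing ring B by a 6-(enolendo)-exo-trig aldol addition, after which 14 loses water by E1cB elimination. The closest known reactions are the Robinson annulation in its α-silyl vinyl ketone form for preformed lithium enolates, the spiroannulation of α-branched aldehydes and the deconjugative α-alkylation of β-cyclocitral dienolates. The new stereocentre C6 is controlled by C10: with bromine equatorial on ring A the enone should approach C6 along the axial trajectory, on the face away from the axial C11 methyl that flanks the other face, so that C5 ends trans to bromine. The step needs C14 deprotonation, C6 rather than C14 attack and this facial selectivity; the first is secured by the cis relation of methyl and formyl group, the second by the kinetic α-reactivity of lithium dienolates towards a reactive acceptor at low temperature, and the third rests on the conformational bias described.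

Step 7
Reactants: 15 (6S,10R)-10-bromochamigra-1,7(14)-dien-3-one; 16 N-phenylbis(trifluoromethanesulfonimide)
Product: 18 (6S,10R)-10-bromochamigra-2,7(14)-dien-3-yl trifluoromethanesulfonate, via lithium enolate 17 (not isolated)
Conditions: LiBH(s-Bu)3, THF, −78 °C; then PhNTf2, −78 → 0 °C
Reagents that add atoms: N-phenylbis(trifluoromethanesulfonimide), O=S(=O)(N(c1ccccc1)S(=O)(=O)C(F)(F)F)C(F)(F)F
Why: Conjugate reduction in which LiBH(s-Bu)3 delivers hydride to C1 of the enone, which carries no β-substituent other than the ring, to give the C2=C3 lithium enolate 17 regiospecifically, and O-sulfonylation with PhNTf2 fixes that alkene position as the enol triflate without creating a stereocentre.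

Step 8
Reactants: 18 (6S,10R)-10-bromochamigra-2,7(14)-dien-3-yl trifluoromethanesulfonate; 19 dimethylzinc
Product: 20 (6S,10R)-10-bromochamigra-2,7(14)-diene (10-bromo-β-chamigrene)
Conditions: Me2Zn, Pd(PPh3)4 (cat.), THF, 0 °C → rt
Reagents that add atoms: dimethylzinc, C[Zn]C
Why: Negishi coupling in which zerovalent palladium inserts into the vinyl C–O bond of the triflate much faster than into the hindered secondary alkyl bromide, so that transmetallation from Me2Zn and reductive elimination place the methyl group on C3 and leave the alkene at C2=C3.

Step 9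
Reactants: 20 (6S,10R)-10-bromochamigra-2,7(14)-diene; 21 3-chloroperoxybenzoic acid
Product: 22 (2S,3R,6S,10R)-10-bromo-2,3-epoxychamigr-7(14)-ene (oxirane on the ring-B face anti to C7)
Conditions: mCPBA (1.05 equiv), CH2Cl2, −20 → 0 °C
Reagents that add atoms: 3-chloroperoxybenzoic acid, OOC(=O)c1cccc(Cl)c1
Why: Prilezhaev epoxidation takes the trisubstituted C2=C3 alkene, more electron-rich and more open than the 1,1-disubstituted C7=C14 alkene beside the spiro centre, and because C7 should sit axial on C6 in the half-chair of ring B (the bulkier C11 equatorial) the peracid should add to the face anti to C7 and give the (2S,3R)-epoxide.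

Step 10
Reactants: 22 (2S,3R,6S,10R)-10-bromo-2,3-epoxychamigr-7(14)-ene; 23 pyridinium chloride
Product: 24 (2R,3R,6S,10R)-10-bromo-2-chlorochamigr-7(14)-en-3-ol
Conditions: pyridinium chloride, CH2Cl2, 0 °C → rt
Reagents that add atoms: pyridinium chloride, [Cl-].c1cc[nH+]cc1
Why: Acid-assisted SN2 opening governed by the Fürst–Plattner rule, in which, with C7 axial on the chair of ring B, only chloride attack at the secondary carbon C2 from the C7 face gives the trans-diaxial chlorohydrin, the pattern known from steroidal 5α,6α-epoxides, so C2 should be inverted to (R) while the C3–O bond and its configuration stay intact and the weakly acidic salt spares the exocyclic alkene.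

Step 11
Reactants: 24 (2R,3R,6S,10R)-10-bromo-2-chlorochamigr-7(14)-en-3-ol; 25 bromotrimethylsilane
Product: 26 (2R,3R,6S,10R)-3,10-dibromo-2-chlorochamigr-7(14)-ene
Conditions: Me3SiBr (1.2 equiv), CH2Cl2, −40 → 0 °C
Reagents that add atoms: bromotrimethylsilane, C[Si](C)(C)Br
Why: Deoxybromination of a tertiary alcohol with bromotrimethylsilane, in which the silylated hydroxyl leaves with neighbouring-group participation by the antiperiplanar C2 chlorine and bromide should open the resulting chloronium ion at the tertiary carbon C3 in the diaxial sense from the face the oxygen left, so that C3 is substituted with net retention and the chloride stays on C2.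

## Compound list

1 | geranyl acetate, (2E)-3,7-dimethylocta-2,6-dien-1-yl acetate | CC(C)=CCC/C(C)=C/COC(C)=O | starting material
2 | potassium peroxymonosulfate (active salt of Oxone) | [K+].[O-]S(=O)(=O)OO | starting material
3 | (S)-6,7-epoxygeranyl acetate, (2E)-5-[(2S)-3,3-dimethyloxiran-2-yl]-3-methylpent-2-en-1-yl acetate | CC1(C)O[C@H]1CC/C(C)=C/COC(C)=O | intermediate
4 | [(1R,3S)-3-hydroxy-2,2-dimethyl-6-methylidenecyclohexyl]methyl acetate (hydroxyl and acetoxymethyl cis) | CC(=O)OC[C@@H]1C(=C)CC[C@H](O)C1(C)C | intermediate
5 | tetrabromomethane | BrC(Br)(Br)Br | starting material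
6 | [(1R,3R)-3-bromo-2,2-dimethyl-6-methylidenecyclohexyl]methyl acetate (bromine and acetoxymethyl trans) | CC(=O)OC[C@@H]1C(=C)CC[C@@H](Br)C1(C)C | intermediate
7 | [(1R,3R)-3-bromo-2,2-dimethyl-6-methylidenecyclohexyl]methanol | OC[C@@H]1C(=C)CC[C@@H](Br)C1(C)C | intermediate
8 | (1R,3R)-3-bromo-2,2-dimethyl-6-methylidenecyclohexane-1-carbaldehyde (bromo-γ-cyclocitral) | O=C[C@@H]1C(=C)CC[C@@H](Br)C1(C)C | intermediate (not isolated)
9 | (5R)-5-bromo-2,6,6-trimethylcyclohex-1-ene-1-carbaldehyde | CC1=C(C=O)C(C)(C)[C@H](Br)CC1 | intermediate
10 | 3-(trimethylsilyl)but-3-en-2-one | CC(=O)C(=C)[Si](C)(C)C | starting material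
11 | lithium (E)-[(3R)-3-bromo-2,2-dimethyl-6-methylidenecyclohexylidene]methanolate (oxygen on the side of the methylidene carbon) | [Li]O/C=C1\C(=C)CC[C@@H](Br)C1(C)C | intermediate (not isolated)
12 | (1S,3R)-3-bromo-2,2-dimethyl-6-methylidene-1-[3-oxo-2-(trimethylsilyl)butyl]cyclohexane-1-carbaldehyde (either epimer at the silyl-bearing carbon) | C=C1CC[C@@H](Br)C(C)(C)[C@]1(C=O)CC(C(C)=O)[Si](C)(C)C | intermediate (not isolated)
13 | (1S,3R)-3-bromo-2,2-dimethyl-6-methylidene-1-(3-oxobutyl)cyclohexane-1-carbaldehyde | C=C1CC[C@@H](Br)C(C)(C)[C@]1(C=O)CCC(C)=O | intermediate (not isolated)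
14 | (6S,10R)-10-bromo-1-hydroxychamigr-7(14)-en-3-one (either C1 epimer) | C=C1CC[C@@H](Br)C(C)(C)[C@]12CCC(=O)CC2O | intermediate (not isolated)
15 | (6S,10R)-10-bromochamigra-1,7(14)-dien-3-one | C=C1CC[C@@H](Br)C(C)(C)[C@]12CCC(=O)C=C2 | intermediate
16 | N-phenylbis(trifluoromethanesulfonimide) | O=S(=O)(N(c1ccccc1)S(=O)(=O)C(F)(F)F)C(F)(F)F | starting material
17 | lithium (6S,10R)-10-bromochamigra-2,7(14)-dien-3-olate | C=C1CC[C@@H](Br)C(C)(C)[C@]12CCC(O[Li])=CC2 | intermediate (not isolated)
18 | (6S,10R)-10-bromochamigra-2,7(14)-dien-3-yl trifluoromethanesulfonate | C=C1CC[C@@H](Br)C(C)(C)[C@]12CCC(OS(=O)(=O)C(F)(F)F)=CC2 | intermediate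
19 | dimethylzinc | C[Zn]C | starting material
20 | (6S,10R)-10-bromochamigra-2,7(14)-diene (10-bromo-β-chamigrene) | C=C1CC[C@@H](Br)C(C)(C)[C@]12CCC(C)=CC2 | intermediate
21 | 3-chloroperoxybenzoic acid | OOC(=O)c1cccc(Cl)c1 | starting material
22 | (2S,3R,6S,10R)-10-bromo-2,3-epoxychamigr-7(14)-ene | C=C1CC[C@@H](Br)C(C)(C)[C@]12CC[C@@]3(C)O[C@H]3C2 | intermediate
23 | pyridinium chloride | [Cl-].c1cc[nH+]cc1 | starting material
24 | (2R,3R,6S,10R)-10-bromo-2-chlorochamigr-7(14)-en-3-ol | C=C1CC[C@@H](Br)C(C)(C)[C@]12CC[C@@](C)(O)[C@H](Cl)C2 | intermediate
25 | bromotrimethylsilane | C[Si](C)(C)Br | starting material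
26 | (2R,3R,6S,10R)-3,10-dibromo-2-chlorochamigr-7(14)-ene, (2R,6S,8R,9R)-2,9-dibromo-8-chloro-1,1,9-trimethyl-5-methylidenespiro[5.5]undecane | C=C1CC[C@@H](Br)C(C)(C)[C@]12CC[C@@](C)(Br)[C@H](Cl)C2 | target

## Step count and risks

Total step count: 11. Longest linear sequence: 11 steps (1 → 26).

Steps most likely to fail:

Step 6. The dienolate may form its new bond through C14 instead of C6, the enone may approach the wrong face of C6, or the dienolate carbon may displace the C10 bromide internally (cyclopropane closure).

Step 3. At the neopentylic carbon the alkoxyphosphonium ion may lose a proton or undergo methyl migration faster than bromide displaces it. The fallback sets out from 3 and comes back at 9; it makes the C–Br bond on the open chain and closes ring A through a bromonium ion of fixed configuration. Opening of epoxide 3 at its secondary carbon with Li2NiBr4 (THF, rt; SN2, inversion) would give the bromohydrin (2E,6R)-6-bromo-7-hydroxy-3,7-dimethyloct-2-en-1-yl acetate F1. Ionisation of its tertiary hydroxyl with bromine participation (catalytic TfOH, (CF3)2CHOH, 0 °C) would give the bromonium ion, which closes onto the 2,3-alkene to give [(1S,3R)-3-bromo-2,2-dimethyl-6-methylidenecyclohexyl]methyl acetate F2, the C6 epimer of 6; any endocyclic alkene isomers converge later. Methanolysis as in step 4 would give [(1S,3R)-3-bromo-2,2-dimethyl-6-methylidenecyclohexyl]methanol F3. Oxidation and isomerisation as in step 5, through (1S,3R)-3-bromo-2,2-dimethyl-6-methylidenecyclohexane-1-carbaldehyde F4, would give 9.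

Step 11. Hydrogen bromide formed from the silyl bromide may add to or isomerise the C7=C14 alkene, or the C3 cation may lose a proton. The fallback sets out from 24 and comes back at 26. The hydroxyl of 24 would be activated under neutral conditions with 1-bromo-N,N,2-trimethylprop-1-en-1-amine (CH2Cl2, 0 °C), which turns it into an imidate-type leaving group and releases only an amide. Chlorine participation and bromide return would then give 26 directly. This fallback makes no new compound (F0).

## Further compounds

F1 | step 3 | (2E,6R)-6-bromo-7-hydroxy-3,7-dimethyloct-2-en-1-yl acetate | CC(C)(O)[C@H](Br)CC/C(C)=C/COC(C)=O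
F2 | step 3 | [(1S,3R)-3-bromo-2,2-dimethyl-6-methylidenecyclohexyl]methyl acetate | CC(=O)OC[C@H]1C(=C)CC[C@@H](Br)C1(C)C
F3 | step 3 | [(1S,3R)-3-bromo-2,2-dimethyl-6-methylidenecyclohexyl]methanol | OC[C@H]1C(=C)CC[C@@H](Br)C1(C)C
F4 | step 3 | (1S,3R)-3-bromo-2,2-dimethyl-6-methylidenecyclohexane-1-carbaldehyde | O=C[C@H]1C(=C)CC[C@@H](Br)C1(C)C
F0 | step 11 | none | none
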